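**Retrosynthetic overview**

- Ring labels: unit 1 = rings A (benzo), C (pyranone) and B (4-hydroxyphenyl); unit 2 = rings D (benzo) and F (pyranone); ring E = the central anisole.
- Feature: ring E is 1,3,4-substituted. E1 carries C2 of ring F (a carboxyl-level carbon), E3 carries C3 of ring C, and E4 carries OMe. This is the pattern formed when an alkyne MeO–C≡C–R adds across C3/C6 of methyl coumalate and CO2 is lost.
- Disconnections: ring F by Baker–Venkataraman rearrangement and cyclodehydration from a ring E benzoic acid and 2-hydroxy-4,6-bis(benzyloxy)acetophenone; ring E (bonds E2–E3 and E4–E5) by pyranone/ynol ether cycloaddition; the C3–C(sp) bond by Negishi coupling of a 3-iodoflavone; ring C by diketone cyclodehydration.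
- Ring order: ring C (step 3), ring E (step 6), ring F (step 11). Rings A, B and D come with the starting materials. Four benzyl ethers mask the free phenols and are removed last.

Key step: step 6

Remark: the target has no stereocenter and no configuration is given for the hindered C3–ring E axis, so no stereocontrol is planned; 2',6'-dihydroxy-4'-methoxyacetophenone is taken as a purchasable starting material.

**Step 1**
Reactants: 1 2',6'-dihydroxy-4'-methoxyacetophenone
Product: 2 2'-(benzyloxy)-6'-hydroxy-4'-methoxyacetophenone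
Conditions: BnBr (1.05 equiv), K2CO3 (1.1 equiv), acetone, reflux
Reagents that add atoms: benzyl bromide, BrCc1ccccc1
Why: Williamson etherification takes the phenol that is not chelated and should stop at the mono-ether, because the remaining phenol is locked in a hydrogen bond to the ketone.

**Step 2**
Reactants: 2 2'-(benzyloxy)-6'-hydroxy-4'-methoxyacetophenone; 3 4-(benzyloxy)benzoic acid
Product: 5 1-[2-(benzyloxy)-6-hydroxy-4-methoxyphenyl]-3-[4-(benzyloxy)phenyl]propane-1,3-dione, via 4-(benzyloxy)benzoyl chloride 4 (not isolated)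
Conditions: 3, (COCl)2, DMF (cat.), CH2Cl2, rt, evaporate; 2, LiN(SiMe3)2 (3.2 equiv), THF, −78 to −10 °C, then 4, −78 °C to rt; aq HCl
Reagents that add atoms: none
Why: Acylation of the lithium phenoxide–enolate dianion of an ortho-hydroxyacetophenone by an aroyl chloride (one-flask variant of the Baker–Venkataraman diketone synthesis) should give the ortho-hydroxy 1,3-diketone, the third equivalent of base taking up the acidic diketone proton.

**Step 3**
Reactants: 5 1-[2-(benzyloxy)-6-hydroxy-4-methoxyphenyl]-3-[4-(benzyloxy)phenyl]propane-1,3-dione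
Product: 6 5-(benzyloxy)-2-[4-(benzyloxy)phenyl]-7-methoxy-4H-chromen-4-one
Conditions: p-TsOH·H2O (10 mol %), toluene, 90 °C, 4 Å MS
Reagents that add atoms: none
Why: Acid-catalysed cyclodehydration of the ortho-hydroxy 1,3-diketone (phenol adds to the enolised aryl ketone, water is lost) closes pyranone ring C, and a catalytic sulfonic acid in toluene is mild enough to keep the peri benzyl ether.

**Step 4**
Reactants: 6 5-(benzyloxy)-2-[4-(benzyloxy)phenyl]-7-methoxy-4H-chromen-4-one
Product: 7 5-(benzyloxy)-2-[4-(benzyloxy)phenyl]-3-iodo-7-methoxy-4H-chromen-4-one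
Conditions: LiN(i-Pr)2 (1.2 equiv), THF, −78 °C; I2 (1.3 equiv), −78 °C to rt
Reagents that add atoms: iodine, II
Why: Directed lithiation of the flavone at C3, the vinylic position next to the coordinating C4 carbonyl, followed by iodine quench is the established route to 3-iodo-5,7-dialkoxyflavones and avoids electrophilic iodination, which would attack C6 or C8 of the electron-rich ring A.

**Step 5**
Reactants: 7 5-(benzyloxy)-2-[4-(benzyloxy)phenyl]-3-iodo-7-methoxy-4H-chromen-4-one; 8 chloroacetaldehyde dimethyl acetal
Product: 11 5-(benzyloxy)-2-[4-(benzyloxy)phenyl]-7-methoxy-3-(methoxyethynyl)-4H-chromen-4-one, via lithium methoxyacetylide 9 (not isolated), via methoxyethynylzinc chloride 10 (not isolated)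
Conditions: 8 (2.5 equiv), LiNEt2 (3 equiv per 8), THF, 0 °C; ZnCl2, THF, 0 °C; 7, Pd(PPh3)4 (5 mol %), THF, rt to 40 °C; purify on Et3N-deactivated silica
Reagents that add atoms: none
Why: Threefold action of the amide base on the chloroacetal (loss of methanol, loss of HCl, deprotonation) gives the methoxyacetylide, which after transmetalation to zinc should undergo Negishi coupling at the C3–I bond, a coupling known for alkoxyethynylzinc halides with aryl iodides and run under non-acidic conditions that keep the ynol ether intact.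

**Step 6**
Reactants: 11 5-(benzyloxy)-2-[4-(benzyloxy)phenyl]-7-methoxy-3-(methoxyethynyl)-4H-chromen-4-one; 12 methyl coumalate
Product: 14 methyl 3-{5-(benzyloxy)-2-[4-(benzyloxy)phenyl]-7-methoxy-4-oxo-4H-chromen-3-yl}-4-methoxybenzoate, via bridged bicyclic lactone 13 (not isolated)
Conditions: 12 (3 equiv), toluene, 110 °C, sealed tube, Ar, base-washed glass
Reagents that add atoms: none
Why: The electron-poor diene C3=C4–C5=C6 of 12 (lowered in energy by the lactone and the C5 ester) and the electron-rich ynol ether should combine in an asynchronous inverse-demand (4+2) cycloaddition in which the bond from the chromone-bearing alkyne carbon to C6 of 12 runs ahead of the bond from the methoxy-bearing carbon to C3 of 12, and the bridged lactone 13 then expels CO2 by retro-(4+2) reaction at the same temperature, so that ring E appears aromatic without an oxidant. The closest known reactions are the cycloaddition/decarboxylation cascades of methyl coumalate with ynamines, alkoxyalkynes, enol ethers and ketene acetals, which give para-heteroatom-substituted benzoates. Ring E is closed by this intermolecular cycloaddition alone, the E2–E3 and E4–E5 bonds being made in one operation. No stereocenter remains, because the two bridgehead centres of racemic 13 become sp2 carbons when CO2 leaves. The step needs one regiochemistry, methoxy para and the chromonyl group meta to the ester, and the polarisation of both partners secures it: the oxygen lone pair makes the chromone-bearing alkyne carbon the nucleophilic terminus, and C6 of 12, activated by both carbonyl groups, is the electrophilic terminus. A methyl ynol ether has no hydrogen that could be delivered in a retro-ene collapse to a ketene and so should tolerate the heating, and the alkyne sits on the alpha carbon of the chromone enone, where it is cross-conjugated and keeps its nucleophilic character.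

**Step 7**
Reactants: 14 methyl 3-{5-(benzyloxy)-2-[4-(benzyloxy)phenyl]-7-methoxy-4-oxo-4H-chromen-3-yl}-4-methoxybenzoate
Product: 15 3-{5-(benzyloxy)-2-[4-(benzyloxy)phenyl]-7-methoxy-4-oxo-4H-chromen-3-yl}-4-methoxybenzoic acid
Conditions: LiOH·H2O (4 equiv), THF/MeOH/H2O, 40 °C; then 1 M HCl
Reagents that add atoms: lithium hydroxide, [Li+].[OH-]
Why: Saponification by acyl–oxygen cleavage of the unhindered methyl benzoate should proceed while the 2,3-diaryl pyranone is shielded against hydroxide attack at C2, and any ring-opened material recloses on acidification.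

**Step 8**
Reactants: 16 2,4,6-trihydroxyacetophenone
Product: 17 2'-hydroxy-4',6'-bis(benzyloxy)acetophenone
Conditions: BnBr (2.1 equiv), K2CO3 (2.2 equiv), DMF, rt
Reagents that add atoms: benzyl bromide, BrCc1ccccc1
Why: Williamson etherification alkylates the para phenol and one ortho phenol, while the last ortho phenol stays chelated to the acetyl group and unreactive (known selective dibenzylation).

**Step 9**
Reactants: 15 3-{5-(benzyloxy)-2-[4-(benzyloxy)phenyl]-7-methoxy-4-oxo-4H-chromen-3-yl}-4-methoxybenzoic acid; 17 2'-hydroxy-4',6'-bis(benzyloxy)acetophenone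
Product: 18 2-acetyl-3,5-bis(benzyloxy)phenyl 3-{5-(benzyloxy)-2-[4-(benzyloxy)phenyl]-7-methoxy-4-oxo-4H-chromen-3-yl}-4-methoxybenzoate
Conditions: DCC (1.3 equiv), DMAP (0.2 equiv), CH2Cl2, rt
Reagents that add atoms: none
Why: Steglich esterification through the O-acylisourea and the acylpyridinium ion should acylate the chelated phenol under neutral conditions that leave the benzyl ethers and the chromone untouched.

**Step 10**
Reactants: 18 2-acetyl-3,5-bis(benzyloxy)phenyl 3-{5-(benzyloxy)-2-[4-(benzyloxy)phenyl]-7-methoxy-4-oxo-4H-chromen-3-yl}-4-methoxybenzoate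
Product: 19 1-[2,4-bis(benzyloxy)-6-hydroxyphenyl]-3-(3-{5-(benzyloxy)-2-[4-(benzyloxy)phenyl]-7-methoxy-4-oxo-4H-chromen-3-yl}-4-methoxyphenyl)propane-1,3-dione
Conditions: LiN(SiMe3)2 (3 equiv), THF, −78 to 0 °C; aq HCl
Reagents that add atoms: none
Why: Baker–Venkataraman rearrangement, in which the ketone enolate adds to the neighbouring aryl ester and the tetrahedral intermediate opens to the phenoxide 1,3-diketonate (O-to-C acyl shift), with a non-nucleophilic amide base that cannot cleave the ester.

**Step 11**
Reactants: 19 1-[2,4-bis(benzyloxy)-6-hydroxyphenyl]-3-(3-{5-(benzyloxy)-2-[4-(benzyloxy)phenyl]-7-methoxy-4-oxo-4H-chromen-3-yl}-4-methoxyphenyl)propane-1,3-dione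
Product: 20 5-(benzyloxy)-2-[4-(benzyloxy)phenyl]-3-{5-[5,7-bis(benzyloxy)-4-oxo-4H-chromen-2-yl]-2-methoxyphenyl}-7-methoxy-4H-chromen-4-one
Conditions: p-TsOH·H2O (20 mol %), toluene, 90 °C, 4 Å MS
Reagents that add atoms: none
Why: Acid-catalysed cyclodehydration as in step 3 closes pyranone ring F, and a peri benzyl ether lost here would be of no consequence because step 12 removes all four.

**Step 12**
Reactants: 20 5-(benzyloxy)-2-[4-(benzyloxy)phenyl]-3-{5-[5,7-bis(benzyloxy)-4-oxo-4H-chromen-2-yl]-2-methoxyphenyl}-7-methoxy-4H-chromen-4-one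
Product: 21 3-[5-(5,7-dihydroxy-4-oxo-4H-chromen-2-yl)-2-methoxyphenyl]-5-hydroxy-2-(4-hydroxyphenyl)-7-methoxy-4H-chromen-4-one (target)
Conditions: H2 (1 atm), Pd(OH)2/C, THF/MeOH, rt
Reagents that add atoms: none
Why: Hydrogenolysis should cleave the four benzylic C–O bonds while the aryl methyl ethers and the conjugated pyranone C2=C3 bonds stay intact at one atmosphere and room temperature.

**Compound list**

1 | 2',6'-dihydroxy-4'-methoxyacetophenone | CC(=O)c1c(O)cc(OC)cc1O | starting material
2 | 2'-(benzyloxy)-6'-hydroxy-4'-methoxyacetophenone | CC(=O)c1c(O)cc(OC)cc1OCc1ccccc1 | intermediate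
3 | 4-(benzyloxy)benzoic acid | OC(=O)c1ccc(OCc2ccccc2)cc1 | starting material
4 | 4-(benzyloxy)benzoyl chloride | O=C(Cl)c1ccc(OCc2ccccc2)cc1 | intermediate (not isolated)
5 | 1-[2-(benzyloxy)-6-hydroxy-4-methoxyphenyl]-3-[4-(benzyloxy)phenyl]propane-1,3-dione | O=C(CC(=O)c1ccc(OCc2ccccc2)cc1)c1c(O)cc(OC)cc1OCc1ccccc1 | intermediate
6 | 5-(benzyloxy)-2-[4-(benzyloxy)phenyl]-7-methoxy-4H-chromen-4-one | O=c1cc(-c2ccc(OCc3ccccc3)cc2)oc2cc(OC)cc(OCc3ccccc3)c12 | intermediate
7 | 5-(benzyloxy)-2-[4-(benzyloxy)phenyl]-3-iodo-7-methoxy-4H-chromen-4-one | O=c1c(I)c(-c2ccc(OCc3ccccc3)cc2)oc2cc(OC)cc(OCc3ccccc3)c12 | intermediate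
8 | chloroacetaldehyde dimethyl acetal | COC(CCl)OC | starting material
9 | lithium methoxyacetylide | [Li]C#COC | intermediate (not isolated)
10 | methoxyethynylzinc chloride | COC#C[Zn]Cl | intermediate (not isolated)
11 | 5-(benzyloxy)-2-[4-(benzyloxy)phenyl]-7-methoxy-3-(methoxyethynyl)-4H-chromen-4-one | COC#Cc1c(-c2ccc(OCc3ccccc3)cc2)oc2cc(OC)cc(OCc3ccccc3)c2c1=O | intermediate
12 | methyl coumalate | COC(=O)c1ccc(=O)oc1 | starting material
13 | methyl 7-{5-(benzyloxy)-2-[4-(benzyloxy)phenyl]-7-methoxy-4-oxo-4H-chromen-3-yl}-8-methoxy-3-oxo-2-oxabicyclo[2.2.2]octa-5,7-diene-6-carboxylate (racemic, one enantiomer drawn; bridgeheads fixed relative to each other by the bicycle) | COC(=O)C1=C[C@@H]2C(=O)O[C@H]1C(=C2OC)c1c(-c2ccc(OCc3ccccc3)cc2)oc2cc(OC)cc(OCc3ccccc3)c2c1=O | intermediate (not isolated)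
14 | methyl 3-{5-(benzyloxy)-2-[4-(benzyloxy)phenyl]-7-methoxy-4-oxo-4H-chromen-3-yl}-4-methoxybenzoate | COC(=O)c1ccc(OC)c(-c2c(-c3ccc(OCc4ccccc4)cc3)oc3cc(OC)cc(OCc4ccccc4)c3c2=O)c1 | intermediate
15 | 3-{5-(benzyloxy)-2-[4-(benzyloxy)phenyl]-7-methoxy-4-oxo-4H-chromen-3-yl}-4-methoxybenzoic acid | OC(=O)c1ccc(OC)c(-c2c(-c3ccc(OCc4ccccc4)cc3)oc3cc(OC)cc(OCc4ccccc4)c3c2=O)c1 | intermediate
16 | 2,4,6-trihydroxyacetophenone | CC(=O)c1c(O)cc(O)cc1O | starting material
17 | 2'-hydroxy-4',6'-bis(benzyloxy)acetophenone | CC(=O)c1c(O)cc(OCc2ccccc2)cc1OCc1ccccc1 | intermediate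
18 | 2-acetyl-3,5-bis(benzyloxy)phenyl 3-{5-(benzyloxy)-2-[4-(benzyloxy)phenyl]-7-methoxy-4-oxo-4H-chromen-3-yl}-4-methoxybenzoate | CC(=O)c1c(OCc2ccccc2)cc(OCc2ccccc2)cc1OC(=O)c1ccc(OC)c(-c2c(-c3ccc(OCc4ccccc4)cc3)oc3cc(OC)cc(OCc4ccccc4)c3c2=O)c1 | intermediate
19 | 1-[2,4-bis(benzyloxy)-6-hydroxyphenyl]-3-(3-{5-(benzyloxy)-2-[4-(benzyloxy)phenyl]-7-methoxy-4-oxo-4H-chromen-3-yl}-4-methoxyphenyl)propane-1,3-dione | O=C(CC(=O)c1ccc(OC)c(-c2c(-c3ccc(OCc4ccccc4)cc3)oc3cc(OC)cc(OCc4ccccc4)c3c2=O)c1)c1c(O)cc(OCc2ccccc2)cc1OCc1ccccc1 | intermediate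
20 | 5-(benzyloxy)-2-[4-(benzyloxy)phenyl]-3-{5-[5,7-bis(benzyloxy)-4-oxo-4H-chromen-2-yl]-2-methoxyphenyl}-7-methoxy-4H-chromen-4-one | COc1cc(OCc2ccccc2)c2c(=O)c(-c3cc(-c4cc(=O)c5c(OCc6ccccc6)cc(OCc6ccccc6)cc5o4)ccc3OC)c(-c3ccc(OCc4ccccc4)cc3)oc2c1 | intermediate
21 | 3-[5-(5,7-dihydroxy-4-oxo-4H-chromen-2-yl)-2-methoxyphenyl]-5-hydroxy-2-(4-hydroxyphenyl)-7-methoxy-4H-chromen-4-one | COc1cc(O)c2c(=O)c(-c3cc(-c4cc(=O)c5c(O)cc(O)cc5o4)ccc3OC)c(-c3ccc(O)cc3)oc2c1 | target

**Step count and risks**

Total step count: 12. Longest linear sequence: 11 (steps 1–7 and 9–12; step 8 is a one-step side branch).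

Steps most likely to fail:

1. Step 6. The cycloaddition may be slow, because the chromonyl group adds bulk and withdraws some electron density at the reacting alkyne carbon. While it is slow, the ynol ether may be consumed by hydration from traces of acid or water, or by attack of the chromone carbonyl oxygen on the activated alkyne. Fallback: set out from iodide 7 and form the C3–ring E bond directly by Suzuki–Miyaura coupling with purchased [2-methoxy-5-(methoxycarbonyl)phenyl]boronic acid (COC(=O)c1ccc(OC)c(B(O)O)c1), using Pd(OAc)2/SPhos, K3PO4, toluene/H2O, 90 °C. Arylation of 3-iodoflavones by boronic acids is known chemistry. The coupling should give benzoate 14, where the route is rejoined; this fallback makes no compound outside the compound list (F0).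

2. Step 5. Elimination to the acetylide may be incomplete, and the sensitive ynol ether may be lost during coupling or chromatography through hydration to the arylacetate, addition of diethylamine, or amine attack on the pyranone. Fallback: set out from chloroacetal 8, generate acetylide 9 as before and quench it with Bu3SnCl to give tributyl(methoxyethynyl)stannane F1, which is distilled. Stille coupling of this isolated, amine-free and zinc-free nucleophile with iodide 7 (Pd(PPh3)4, toluene, 80 °C) should give ynol ether 11, where the route is rejoined.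

3. Step 4. The amide base or the 3-lithio species may add to C2 of another flavone molecule (conjugate addition, ring opening, self-condensation), or lithiation may be incomplete, giving mixtures. Fallback: set out from diketone 5 and introduce the halogen before ring closure. NBS (1.0 equiv, CH2Cl2, 0 °C) should brominate the enolised central carbon to give 2-bromo-1-[2-(benzyloxy)-6-hydroxy-4-methoxyphenyl]-3-[4-(benzyloxy)phenyl]propane-1,3-dione F2. Acid cyclodehydration (p-TsOH·H2O, toluene, 90 °C) should then give 5-(benzyloxy)-2-[4-(benzyloxy)phenyl]-3-bromo-7-methoxy-4H-chromen-4-one F3. Negishi coupling of this bromide with zinc reagent 10 under a more active catalyst (Pd(P(t-Bu)3)2, THF, 40 °C) rejoins the route at ynol ether 11.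

**Further compounds**

F0 | step 6 | none | none
F1 | step 5 | tributyl(methoxyethynyl)stannane | CCCC[Sn](CCCC)(CCCC)C#COC
F2 | step 4 | 2-bromo-1-[2-(benzyloxy)-6-hydroxy-4-methoxyphenyl]-3-[4-(benzyloxy)phenyl]propane-1,3-dione (racemic, configurationally labile) | O=C(C(Br)C(=O)c1ccc(OCc2ccccc2)cc1)c1c(O)cc(OC)cc1OCc1ccccc1
F3 | step 4 | 5-(benzyloxy)-2-[4-(benzyloxy)phenyl]-3-bromo-7-methoxy-4H-chromen-4-one | O=c1c(Br)c(-c2ccc(OCc3ccccc3)cc2)oc2cc(OC)cc(OCc3ccccc3)c12
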